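The constants of this reaction were hidden from me, but the substrate columns offered one I could carry. I needed it to decide whether the next flask, charged with 0.020 M of substrate, should be left to 15 min or stopped sooner, which hung on whether target would still stand clear of the scatter at the end.

| setting | larch | alder | flask |
|---|---|---|---|
| substrate | 0.028 M | 0.044 M | 0.020 M |
| remark | run made earlier | run made earlier |  |
| time |  |  | 15 min |

| run | time / min | target / % | substrate / % |
|---|---|---|---|
| larch | 1.33 | 14.8 | 70.8 |
| larch | 2.50 | 17.1 | 56.8 |
| larch | 4.00 | 16.1 | 45.4 |
| larch | 6.00 | 12.6 | 36.1 |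
| larch | 10.0 | 9.7 | 27.6 |
| larch | 20.0 | 7.9 | 16.9 |
| alder | 1.33 | 20.4 | 62.6 |
| alder | 2.50 | 20.3 | 45.7 |
| alder | 4.00 | 13.8 | 34.4 |
| alder | 6.00 | 13.9 | 26.0 |
| alder | 10.0 | 8.7 | 17.0 |
| alder | 20.0 | 7.2 | 11.5 |

(each reading ± 1 percentage point)

- percentages count the substrate that a species holds: one target counts as two

- amount of target in percent of the substrate charged, at 1.5 min, 5.0 min and 15 min

I worked with the fraction left, f, and not with the amount made. For a second-order loss, 1/f less one grows with the dose D, the charge times the time. Their ratio is the apparent second-order constant k. It drifted: the larch run gave 10.7 /M/min at 4.00 min but 8.78 /M/min at 20.0 min, so I read it at a matching dose. The flask reaches 18.0 M·s at 15 min, and the larch run had 16.8 M·s at 10.0 min, whose reading gave k = 9.37 /M/min, the dose-matched constant.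

So f = 1/(1 + kD) put the substrate left in the flask at 26.2% at 15 min. In the larch run, target held 13.4% of the substrate gone at 10.0 min and 9.51% at 20.0 min. Their mean, 11.5%, gave me 8.45% of target at the end, against a scatter of 1 percentage point, so I kept the charge and the stop.

The forecast said 12.5%, 13.5% and 9%, the last above my figure, noting: “Late values rise slightly at lower concentration”. The flask gave 14.4%, 13.8% and 9.22% of target.

    substrate + target → side product (k = 10.0 /M/min)
    target ⇌ isomer of the product (K = 5.00, k = 0.420 /min)
    2 substrate ⇌ target (K = 92.0 /M, k = 5.00 /M/min)

At 15 min, target in the flask was being made at 0.860 of the rate at which it was used up, each step taken net, and the substrate stood at 26.2%, against the 26.2% that k had given. Put on the alder run at 6.00 min, where the dose was 15.8 M·s against the 16.8 M·s at which k was read, the same k gives 28.8% of substrate left, and the reading there was 26.0%.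

The data are simulated with made-up constants.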